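The readings stem from a simulated flask with made-up constants; the scatter is artificial.

If one capture agent makes one trapped intermediate, the trapped intermediate in a flask cannot pass the capture agent charged. So I reckoned with the capacity, the capture agent charged as a fraction of the substrate charged: 10.0 % in this flask. There the capture agent was the limiting reagent, with less of it than of substrate.

in all of them: substrate 0.40 M

| flask | capture agent | remark | time |
|---|---|---|---|
| alder | 0.020 M | run made earlier |  |
| birch | 0.080 M | run made earlier |  |
| flask | 0.0400 M |  | 20 min |

| run | time / min | product / % | trapped intermediate / % | substrate / % |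
|---|---|---|---|---|
| alder | 1.50 | 2 | 4 | 0 |
| alder | 4.00 | 3 | 6 | 0 |
| alder | 8.00 | 2 | 4 | 0 |
| alder | 12.0 | 2 | 3 | 1 |
| birch | 3.00 | 0 | 17 | 2 |
| birch | 6.00 | 0 | 19 | 0 |
| birch | 10.0 | 3 | 21 | 0 |
| birch | 12.0 | 0 | 19 | 1 |

(each reading ± 1.5 percentage points)

- candidate steps: substrate -> intermediate A; intermediate A <-> intermediate B; substrate -> product; product -> intermediate B; capture agent + intermediate B -> trapped intermediate

I read the runs as a ladder. The first rung was substrate: in the alder run it read 0 % at 1.50 min. The second rung was the filling of the capacity. At that same time, the reading of trapped intermediate in the alder run stood at 80.0 % of that run's capacity of 5.00 %. Later it averaged 4.33 %. The birch run averaged 19.7 % after its first reading, against a capacity of 20.0 %. The third rung was product, which averaged 1.50 % over both runs, with a scatter of 1.5 percentage points on each reading.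

My rule for the share was product over product plus trapped intermediate, with product held at that average and trapped intermediate at the capacity once filled. At 20 min, later than any reading, that gave 13.0 %. At 80 s, taking the alder fill, it gave 15.8 %. At 8.0 s, the candidate steps put product one step from substrate and trapped intermediate further off, so I expected a high share.

* share of product in product plus trapped intermediate at 8.0 s
* share of product in product plus trapped intermediate at 80 s
* share of product in product plus trapped intermediate at 20 min

The forecast gave 50 %, 16 % and 13 %, reading that product “does not grow with time”.

The flask gave 97.0 %, 37.7 % and 0.661 %.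

    substrate → intermediate A (k = 0.0530 s⁻¹)
    intermediate A ⇌ intermediate B (K = 0.840, k = 0.0300 s⁻¹)
    substrate → product (k = 0.00260 s⁻¹)
    product → intermediate B (k = 0.00360 s⁻¹)
    capture agent + intermediate B → trapped intermediate (k = 0.120 L mol⁻¹ s⁻¹)

My share at the end was higher than this. At 20.0 min the flask held 10.0 % of trapped intermediate, which is the capacity of 10.0 %, and 0.0665 % of product, and the rule on these gives 0.661 %. A neighbour flask with 0.16 M of capture agent has a capacity of 40.0 %. At 20.0 min it held 40.0 % of trapped intermediate and 0.0665 % of product, a share of 0.166 %.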